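**Retrosynthetic overview**
1. Target 25 ⇐ chiral-phase resolution of racemic hemiketal 24, the ring-closed tautomer of the 1-(2-hydroxyaryl)-1,3-diketone 23 released by global hydrogenolysis of the pentabenzyl diketone 22.
2. 22 ⇐ oxidation of β-hydroxy ketone 21 ⇐ intermolecular aldol addition of the lithium enolate of acetophenone 10 to arylacetaldehyde 18 (this makes the C2–C3 bond of the chromanone).
3. 10 ⇐ benzylation and Hoesch acetylation of 5-heptylresorcinol 7 ⇐ Wittig, hydrogenation and demethylation from 3,5-dimethoxybenzaldehyde.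
4. 18 ⇐ oxidative cleavage of allyl benzoate 16 ⇐ Vilsmeier formylation, Pinnick oxidation and benzylation of allylarene 12 ⇐ 3,5-bis(benzyloxy)benzyl bromide + vinylmagnesium bromide.
5. Ring order: both benzene rings are bought; the only ring formed is the 2-hydroxy-dihydropyranone, closed last and spontaneously.

Assumption: C2 is a hemiketal carbon that can open to the diketone, so no reagent can fix it irreversibly; the route makes the racemate, the (R)-enantiomer is isolated by resolution, and it is assumed to be configurationally stable when kept cold, neutral and dry.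

**Step 1**
Reactants: 1 3,5-dimethoxybenzaldehyde; 2 hexyltriphenylphosphonium bromide
Product: 4 1-(hept-1-en-1-yl)-3,5-dimethoxybenzene (E/Z mixture), via hexylidenetriphenylphosphorane 3 (not isolated)
Conditions: KOtBu, THF, 0 °C; then 1, 0 °C → rt
Reagents that add atoms: none
Why: Wittig olefination of an aromatic aldehyde with a non-stabilised ylide is dependable, and the E/Z ratio is irrelevant because the alkene is saturated in the next step.

**Step 2**
Reactants: 4 1-(hept-1-en-1-yl)-3,5-dimethoxybenzene
Product: 5 1-heptyl-3,5-dimethoxybenzene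
Conditions: H2 (1 atm), 10% Pd/C, EtOAc, rt
Reagents that add atoms: none
Why: Catalytic hydrogenation of the styrenyl C=C over Pd/C is fast and leaves aryl methyl ethers untouched.

**Step 3**
Reactants: 5 1-heptyl-3,5-dimethoxybenzene
Product: 7 5-heptylbenzene-1,3-diol, via bis(dibromoboryl) aryl ether 6 (not isolated)
Conditions: BBr3, CH2Cl2, −78 °C → rt; then H2O, 0 °C
Reagents that add atoms: none
Why: Lewis-acid ether cleavage with BBr3 (through the aryloxyboranes) cleanly frees both phenols of an alkylresorcinol dimethyl ether.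

**Step 4**
Reactants: 7 5-heptylbenzene-1,3-diol
Product: 9 1-(2,4-dihydroxy-6-heptylphenyl)ethan-1-one, via ketiminium chloride 8 (not isolated)
Conditions: MeCN, ZnCl2, HCl (g), Et2O, 0 °C → rt; then H2O, reflux
Reagents that add atoms: acetonitrile CC#N; water O
Why: Hoesch acylation occurs once only, ortho to the alkyl chain and para to a hydroxyl (as with orcinol), because the ketiminium salt deactivates the ring; hydrolysis gives the ketone and the minor 2,6-dihydroxy isomer is removed by crystallisation.

**Step 5**
Reactants: 9 1-(2,4-dihydroxy-6-heptylphenyl)ethan-1-one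
Product: 10 1-[2,4-bis(benzyloxy)-6-heptylphenyl]ethan-1-one
Conditions: BnBr (2.5 equiv), K2CO3, DMF, 70 °C
Reagents that add atoms: benzyl bromide BrCc1ccccc1
Why: Williamson ether synthesis in warm K2CO3/DMF also alkylates the hydrogen-bonded ortho-hydroxyl, and benzyl is chosen because it can be removed at the end under neutral conditions.

**Step 6**
Reactants: 11 3,5-bis(benzyloxy)benzyl bromide
Product: 12 1-allyl-3,5-bis(benzyloxy)benzene
Conditions: CH2=CHMgBr (1.5 equiv), CuI (10 mol %), THF, −20 °C → rt
Reagents that add atoms: vinylmagnesium bromide C=C[Mg]Br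
Why: Copper-catalysed Grignard cross-coupling (Kochi type) of a benzylic bromide with vinylmagnesium bromide gives the allylarene directly, and benzyl ethers are inert to it.

**Step 7**
Reactants: 12 1-allyl-3,5-bis(benzyloxy)benzene
Product: 14 2-allyl-4,6-bis(benzyloxy)benzaldehyde, via aryl iminium chloride 13 (not isolated)
Conditions: POCl3, DMF, 0 °C → 50 °C; then ice-water
Reagents that add atoms: N,N-dimethylformamide CN(C)C=O; water O
Why: Vilsmeier–Haack formylation goes para to one benzyloxy group and ortho to the alkyl substituent rather than between the two ethers, and the terminal alkene and benzyl ethers do not react with the chloroiminium reagent.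

**Step 8**
Reactants: 14 2-allyl-4,6-bis(benzyloxy)benzaldehyde
Product: 15 2-allyl-4,6-bis(benzyloxy)benzoic acid
Conditions: NaClO2, NaH2PO4, 2-methyl-2-butene (10 equiv), t-BuOH/THF/H2O, rt
Reagents that add atoms: sodium chlorite [Na+].[O-]Cl=O
Why: Pinnick oxidation converts even hindered electron-rich benzaldehydes into acids, and the excess 2-methyl-2-butene traps HOCl before it can attack the allyl group or the ring.

**Step 9**
Reactants: 15 2-allyl-4,6-bis(benzyloxy)benzoic acid
Product: 16 benzyl 2-allyl-4,6-bis(benzyloxy)benzoate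
Conditions: BnBr (1.2 equiv), K2CO3, DMF, rt
Reagents that add atoms: benzyl bromide BrCc1ccccc1
Why: O-Alkylation of the carboxylate (SN2 on benzyl bromide) is unaffected by the two ortho substituents that would block a Fischer esterification.

**Step 10**
Reactants: 16 benzyl 2-allyl-4,6-bis(benzyloxy)benzoate
Product: 18 benzyl 2,4-bis(benzyloxy)-6-(2-oxoethyl)benzoate, via vicinal diol 17 (not isolated)
Conditions: OsO4 (2 mol %), NaIO4 (4 equiv), 2,6-lutidine, dioxane/H2O 3:1, rt; used at once
Reagents that add atoms: osmium tetroxide O=[Os](=O)(=O)=O (catalytic oxygen carrier); sodium periodate [Na+].[O-]I(=O)(=O)=O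
Why: Lemieux–Johnson oxidative cleavage (osmylation then periodate glycol fission, lutidine-buffered) shortens the allyl group to the arylacetaldehyde without touching the benzyl ethers or the ester.

**Step 11**
Reactants: 10 1-[2,4-bis(benzyloxy)-6-heptylphenyl]ethan-1-one; 18 benzyl 2,4-bis(benzyloxy)-6-(2-oxoethyl)benzoate
Product: 21 benzyl 2,4-bis(benzyloxy)-6-{4-[2,4-bis(benzyloxy)-6-heptylphenyl]-2-hydroxy-4-oxobutyl}benzoate (racemic), via lithium enolate 19 (not isolated), via lithium aldolate 20 (not isolated)
Conditions: LDA (1.0 equiv), 10 (1.05 equiv), THF, −78 °C; then 18 (0.85 equiv), −78 °C, 20 min; AcOH/THF quench at −78 °C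
Reagents that add atoms: none
Why: In this kinetic lithium-enolate aldol addition the hindered methyl ketone has one enolisable site and does not self-condense, addition at −78 °C outruns proton transfer, and the cold acidic quench prevents retro-aldol and lactonisation onto the benzyl ester; the new carbinol centre is racemic and is removed in step 12.

**Step 12**
Reactants: 21 racemic β-hydroxy ketone
Product: 22 benzyl 2,4-bis(benzyloxy)-6-{4-[2,4-bis(benzyloxy)-6-heptylphenyl]-2,4-dioxobutyl}benzoate
Conditions: Dess–Martin periodinane (1.2 equiv), CH2Cl2, 0 °C → rt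
Reagents that add atoms: none
Why: Dess–Martin oxidation of a β-hydroxy ketone to the β-diketone is neutral and mild, so the benzyl ester and ethers survive, and the small excess avoids over-oxidation at the central methylene.

**Step 13**
Reactants: 22 pentabenzyl 1,3-diketone
Product: 24 rac-2-[(5-heptyl-2,7-dihydroxy-4-oxo-3,4-dihydro-2H-chromen-2-yl)methyl]-4,6-dihydroxybenzoic acid, via open-chain diketo acid 23 (not isolated)
Conditions: H2 (1 atm), 10% Pd/C, EtOAc, rt; filter, concentrate below 30 °C
Reagents that add atoms: none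
Why: Neutral hydrogenolysis removes the four benzyl ethers and the benzyl ester without acid or base, and the freed ortho-phenol adds spontaneously to the distal ketone (ring–chain tautomerism) to close the 2-hydroxychroman-4-one; C2 forms without control, hence racemic.

**Step 14**
Reactants: 24 racemic hemiketal acid
Product: 25 2-{[(2R)-5-heptyl-2,7-dihydroxy-4-oxo-3,4-dihydro-2H-chromen-2-yl]methyl}-4,6-dihydroxybenzoic acid
Conditions: preparative chiral HPLC, immobilised cellulose tris(3,5-dichlorophenylcarbamate), hexane/EtOAc/0.1% HCO2H, 5 °C; fractions evaporated cold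
Reagents that add atoms: none
Why: Chiral-phase chromatographic resolution separates the two enantiomers, which differ only at C2; the (R)-fraction is assigned by ECD against the calculated spectrum, and cold, base-free handling suppresses the ring opening that would racemise C2.

**Compound list**
1 | 3,5-dimethoxybenzaldehyde | COc1cc(C=O)cc(OC)c1 | starting material
2 | hexyltriphenylphosphonium bromide | CCCCCC[P+](c1ccccc1)(c1ccccc1)c1ccccc1.[Br-] | starting material
3 | hexylidenetriphenylphosphorane | CCCCCC=P(c1ccccc1)(c1ccccc1)c1ccccc1 | intermediate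
4 | 1-(hept-1-en-1-yl)-3,5-dimethoxybenzene (E/Z mixture) | CCCCCC=Cc1cc(OC)cc(OC)c1 | intermediate
5 | 1-heptyl-3,5-dimethoxybenzene | CCCCCCCc1cc(OC)cc(OC)c1 | intermediate
6 | 1,3-bis(dibromoboryloxy)-5-heptylbenzene | CCCCCCCc1cc(OB(Br)Br)cc(OB(Br)Br)c1 | intermediate
7 | 5-heptylbenzene-1,3-diol (5-heptylresorcinol) | CCCCCCCc1cc(O)cc(O)c1 | intermediate
8 | 1-(2,4-dihydroxy-6-heptylphenyl)ethan-1-iminium chloride | CCCCCCCc1cc(O)cc(O)c1C(C)=[NH2+].[Cl-] | intermediate
9 | 1-(2,4-dihydroxy-6-heptylphenyl)ethan-1-one | CCCCCCCc1cc(O)cc(O)c1C(C)=O | intermediate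
10 | 1-[2,4-bis(benzyloxy)-6-heptylphenyl]ethan-1-one | CCCCCCCc1cc(OCc2ccccc2)cc(OCc2ccccc2)c1C(C)=O | intermediate
11 | 3,5-bis(benzyloxy)benzyl bromide | BrCc1cc(OCc2ccccc2)cc(OCc2ccccc2)c1 | starting material
12 | 1-allyl-3,5-bis(benzyloxy)benzene | C=CCc1cc(OCc2ccccc2)cc(OCc2ccccc2)c1 | intermediate
13 | N-[2-allyl-4,6-bis(benzyloxy)benzylidene]-N-methylmethanaminium chloride | C=CCc1cc(OCc2ccccc2)cc(OCc2ccccc2)c1C=[N+](C)C.[Cl-] | intermediate
14 | 2-allyl-4,6-bis(benzyloxy)benzaldehyde | C=CCc1cc(OCc2ccccc2)cc(OCc2ccccc2)c1C=O | intermediate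
15 | 2-allyl-4,6-bis(benzyloxy)benzoic acid | C=CCc1cc(OCc2ccccc2)cc(OCc2ccccc2)c1C(=O)O | intermediate
16 | benzyl 2-allyl-4,6-bis(benzyloxy)benzoate | C=CCc1cc(OCc2ccccc2)cc(OCc2ccccc2)c1C(=O)OCc1ccccc1 | intermediate
17 | benzyl 2,4-bis(benzyloxy)-6-(2,3-dihydroxypropyl)benzoate (racemic) | OCC(O)Cc1cc(OCc2ccccc2)cc(OCc2ccccc2)c1C(=O)OCc1ccccc1 | intermediate
18 | benzyl 2,4-bis(benzyloxy)-6-(2-oxoethyl)benzoate | O=CCc1cc(OCc2ccccc2)cc(OCc2ccccc2)c1C(=O)OCc1ccccc1 | intermediate
19 | lithium 1-[2,4-bis(benzyloxy)-6-heptylphenyl]ethen-1-olate | [Li+].[O-]C(=C)c1c(CCCCCCC)cc(OCc2ccccc2)cc1OCc1ccccc1 | intermediate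
20 | lithium alkoxide of 21 (racemic) | CCCCCCCc1cc(OCc2ccccc2)cc(OCc2ccccc2)c1C(=O)CC([O-])Cc1cc(OCc2ccccc2)cc(OCc2ccccc2)c1C(=O)OCc1ccccc1.[Li+] | intermediate
21 | benzyl 2,4-bis(benzyloxy)-6-{4-[2,4-bis(benzyloxy)-6-heptylphenyl]-2-hydroxy-4-oxobutyl}benzoate (racemic) | CCCCCCCc1cc(OCc2ccccc2)cc(OCc2ccccc2)c1C(=O)CC(O)Cc1cc(OCc2ccccc2)cc(OCc2ccccc2)c1C(=O)OCc1ccccc1 | intermediate
22 | benzyl 2,4-bis(benzyloxy)-6-{4-[2,4-bis(benzyloxy)-6-heptylphenyl]-2,4-dioxobutyl}benzoate | CCCCCCCc1cc(OCc2ccccc2)cc(OCc2ccccc2)c1C(=O)CC(=O)Cc1cc(OCc2ccccc2)cc(OCc2ccccc2)c1C(=O)OCc1ccccc1 | intermediate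
23 | 2-[4-(2-heptyl-4,6-dihydroxyphenyl)-2,4-dioxobutyl]-4,6-dihydroxybenzoic acid | CCCCCCCc1cc(O)cc(O)c1C(=O)CC(=O)Cc1cc(O)cc(O)c1C(=O)O | intermediate
24 | rac-2-[(5-heptyl-2,7-dihydroxy-4-oxo-3,4-dihydro-2H-chromen-2-yl)methyl]-4,6-dihydroxybenzoic acid | CCCCCCCc1cc(O)cc2c1C(=O)CC(O)(Cc1cc(O)cc(O)c1C(=O)O)O2 | intermediate
25 | 2-{[(2R)-5-heptyl-2,7-dihydroxy-4-oxo-3,4-dihydro-2H-chromen-2-yl]methyl}-4,6-dihydroxybenzoic acid | CCCCCCCc1cc(O)cc2c1C(=O)C[C@@](O)(Cc1cc(O)cc(O)c1C(=O)O)O2 | target

**Totals**
Total steps: 14. Longest linear sequence: 9 (steps 1–5 then 11–14, or equally steps 6–10 then 11–14).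

**Three steps most likely to fail**

Step 11 (aldol addition). The arylacetaldehyde 18 is easily enolised by the basic enolate, and the lithium aldolate 20 can lactonise onto the neighbouring benzyl ester to give a dihydroisocoumarin. The fallback sets out from 10 and comes back at 21. Ketone 10 is converted with LDA and TMSCl (THF, −78 °C) into the silyl enol ether {1-[2,4-bis(benzyloxy)-6-heptylphenyl]ethenoxy}trimethylsilane F1. F1 is then added to aldehyde 18 in a Mukaiyama aldol reaction (BF3·OEt2, CH2Cl2, −78 °C, then aqueous NaHCO3) to give 21. No basic enolate or free alkoxide is present, so neither enolisation of 18 nor lactonisation can compete.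

Step 13 (global hydrogenolysis). Five benzyl groups must be removed, and the product can lose water to the 2-benzylchromone, close to an isocoumarin, or suffer reduction of the C4 ketone if the reaction is prolonged. The fallback sets out from 22 and comes back at 24. It is a non-reductive Lewis-acid debenzylation with BCl3 and pentamethylbenzene as benzyl-cation scavenger (CH2Cl2, −78 °C, cold quench into aqueous NaHCO3/THF). The benzyl groups leave as benzylpentamethylbenzene and 24 forms through the same open-chain acid 23. This path makes no new compound (none F0).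

Step 14 (resolution). The hemiketal may re-equilibrate through the open form on the column or on evaporation, which would erode the enantiomeric purity. The fallback sets out from 24 and comes back at 25. It is a crystallisation-induced dynamic resolution: 24 is stirred in EtOAc/heptane with the N,N-dimethyl-1-phenylethylamine enantiomer that delivers the (R)-acid, so that one diastereomeric salt crystallises while the hemiketal epimerises in solution through 23. The tertiary amine cannot form an enaminone with the diketone. The solid N,N-dimethyl-1-phenylethylammonium 2-{[(2R)-5-heptyl-2,7-dihydroxy-4-oxo-3,4-dihydro-2H-chromen-2-yl]methyl}-4,6-dihydroxybenzoate F2 is collected and partitioned cold between EtOAc and dilute aqueous citric acid to release 25.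

**Further compounds**
F1 | step 11 | {1-[2,4-bis(benzyloxy)-6-heptylphenyl]ethenoxy}trimethylsilane | C=C(O[Si](C)(C)C)c1c(CCCCCCC)cc(OCc2ccccc2)cc1OCc1ccccc1
F0 | step 13 | none | none
F2 | step 14 | N,N-dimethyl-1-phenylethylammonium 2-{[(2R)-5-heptyl-2,7-dihydroxy-4-oxo-3,4-dihydro-2H-chromen-2-yl]methyl}-4,6-dihydroxybenzoate (configuration of the amine not encoded in the SMILES) | CCCCCCCc1cc(O)cc2c1C(=O)C[C@@](O)(Cc1cc(O)cc(O)c1C(=O)[O-])O2.CC([NH+](C)C)c1ccccc1
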